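The trap in this flask is to read a product excess that shows no clear fall as proof that Sbt and Sbt2 exchange.

| setting | Thursday's | Sunday's | flask |
|---|---|---|---|
| Sbt | 0.67 M | 1 M | 1.0 M |
| Sbt2 | 0.67 M | 1 M | 1.0 M |
| Rea | 2.5 M | 1.2 M | 2.50 M |
| remark | run made earlier | run made earlier |  |
| time |  |  | 25 h |
- Thursday's (time / h: Pdt / %, Pdt2 / %, Sbt / %): 8.00: 15, 9, 27; 15.0: 25, 13, 21; 25.0: 27, 8, 16; 30.0: 26, 15, 14
- Sunday's (time / h: Pdt / %, Pdt2 / %, Sbt / %): 8.00: 10, 7, 36; 15.0: 10, 10, 29; 25.0: 18, 8, 22; 30.0: 16, 7, 26

(scatter of a reading: 2 percentage points)
- Rea is single-handed; Sbt and Sbt2 are mirror images of each other, charged as a racemate, each of them at the stated concentration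
- steps under discussion: Int -> Sid2; Rea -> Sid3; Int -> Sid; Rea + Sbt2 -> Pdt2; Rea + Sbt -> Pdt; Sbt <-> Int; Sbt2 <-> Int; Rea <-> Int2
- an excess is the difference of the two amounts in percent of their sum
- an excess is below zero if the other one leads
- the handed part of Rea does not stay in what it makes, so the products of the two hands are mirror images too
1. Pdt and Pdt2 together, in percent of the Sbt and Sbt2 charged together, at 25 h
2. excess of Pdt over Pdt2 in the product at 25 h
3. whether the exchange between Sbt and Sbt2 keeps pace with the reaction: how far the product's excess at 25 h gets from its value without exchange to its value with instant exchange (above 80% keeps pace, below 20% hardly takes part, else lags behind)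

Minutes. The first speaker reported that the eight pairs of readings pool to an excess of Pdt over Pdt2 of 31.2%, at a mean product of 28.0%.

The second speaker objected that in a kinetic resolution without exchange c(Sbt), the hand that leads, thins out ahead of c(Sbt2), so the excess sinks as product builds. With instant exchange the two stay equal and the excess keeps its start value. She proposed to reckon the sinking alone, as a correction. At a modest yield y, the excess is the start excess times one minus D times y, where D, the run-down coefficient, is half of one minus the square of the start excess.

Worked back from the pooled figures, her own reckoning gave a start excess of 35.8% and D of 0.436. At the forecast's yield that is a drop of 5.6 percentage points.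

The first speaker answered that this drop is smaller than the gap between Thursday's and Sunday's pooled excesses, 34.8% and 25.6%, so the readings do not show it plainly.

The forecast stood at 36%, 30% and lags behind, on the ground that “The excess not falling hints at some exchange”.

The flask gives 37.8%, 33.1% and hardly takes part, at 12% of the way.

    Int → Sid2 (k = 0.0430 h⁻¹)
    Rea → Sid3 (k = 0.0560 h⁻¹)
    Int → Sid (k = 0.0320 h⁻¹)
    Rea + Sbt2 → Pdt2 (k = 0.0150 M⁻¹ h⁻¹)
    Rea + Sbt → Pdt (k = 0.0360 M⁻¹ h⁻¹)
    Sbt ⇌ Int (K = 0.550, k = 0.0280 h⁻¹)
    Sbt2 ⇌ Int (K = 0.550, k = 0.0280 h⁻¹)
    Rea ⇌ Int2 (K = 0.230, k = 0.0470 h⁻¹)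

The constants put the start excess at 41.2%, the value instant exchange holds. D at this flask's yield brings that down to 34.4%, close to the 33.1% it shows. The step from Rea to Sid3 and stopping at 25 h together hold the reacted part of this flask at 59.3%, against 70.4% without the step, and that step is part of why the excess stands at 33.1% and not 28.7%. The neighbour flask with 1.0 M of Rea made 17.3% of product, where D gives 38.1%, and its simulated excess is 37.9%.

(The numbers in the tables are calculated with made-up constants.)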